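A direct plan would assemble the E-allylic alcohol A1 in five steps (reduction, bromination, ylide alkylation, Wittig olefination, DIBAL-H), epoxidise it (Katsuki–Sharpless) to A2, open A2 at its distal carbon with the veratryl Grignard reagent A3 under copper catalysis to diol A4, oxidise via α-hydroxy aldehyde A5 to the acid, lactonise and debenzylate A6. Its weakest steps would be: (a) the Wittig olefination, whose E/Z ratio alone would decide the relative configuration, after five steps that create no stereocentre; (b) the epoxide opening, which would spend four equivalents of a Wurtz-prone benzylic Grignard reagent on late enantioenriched material, next to a fully substituted carbon and in competition with Payne rearrangement; (c) the two oxidations, redox adjustment of one carbon through an α-hydroxy aldehyde prone to α-ketol rearrangement.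

**Plan of the new route.** Ring atoms: O1, C2 (C=O), C3 (C–OH), C4, C5. The retrosynthesis cuts the C3–CH2(guaiacyl) bond last (benzylation of a planar C3 enediolate anti to the C4 substituent), returns C3 to the ketone level, where the ring is the flat, achiral 3-hydroxyfuran-2(5H)-one, and cuts that ring at O1–C2, C4–C5 (formaldehyde) and C3–C4 (oxalate). The lactone ring thus arises first and the guaiacyl ring is attached last. Enabling feature: in the five-membered ring C3 lies between C2=O and C4, so a C3 ketone makes H–C4 labile (a dynamic kinetic resolution sets C4) and the C3 carbinol can then be rebuilt from C4. No alkene geometry, benzylic organometallic reagent, epoxide opening or redox adjustment remains.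

Key step: step 3

Remark: the four starting materials are catalogue chemicals; the isotetronic acid of step 2 is drawn as its enol and is assumed to reach its keto tautomer reversibly under the conditions of step 3.

**Step 1**
Reactants: 1 ethyl 3-(3,4-dimethoxyphenyl)propanoate; 2 diethyl oxalate
Product: 3 diethyl 2-(3,4-dimethoxybenzyl)-3-oxobutanedioate (racemic, largely enolised)
Conditions: NaOEt (1.1 equiv), Et2O, 0 °C → rt; cold 1 M HCl
Reagents that add atoms: none
Why: Crossed Claisen condensation, in which the non-enolisable oxalate acylates the ester enolate and the acidic product enolate drives the equilibrium, and the one stereocentre formed is labile and of no consequence.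

**Step 2**
Reactants: 3 diethyl 2-(3,4-dimethoxybenzyl)-3-oxobutanedioate; 4 formaldehyde (37 % aqueous)
Product: 6 4-(3,4-dimethoxybenzyl)-3-hydroxyfuran-2(5H)-one, via keto lactone ester 5 (not isolated)
Conditions: aq HCHO (1.2 equiv), KHCO3 (0.2 equiv), THF–H2O, 0 °C; acidify to pH 2; then 2 M H2SO4–AcOH, 100 °C
Reagents that add atoms: none
Why: Aldol addition (hydroxymethylation) of the doubly activated carbon to formaldehyde is followed by 5-exo-trig lactonisation onto the oxalyl ester, and acid hydrolysis–decarboxylation of the β-keto ester should leave the conjugated, achiral enol.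

**Step 3**
Reactants: 6 4-(3,4-dimethoxybenzyl)-3-hydroxyfuran-2(5H)-one
Product: 8 (3S,4S)-4-(3,4-dimethoxybenzyl)-3-hydroxyoxolan-2-one, via racemic keto tautomer 7 (not isolated)
Conditions: RuCl(p-cymene)[(S,S)-TsDPEN] (2 mol %), HCO2H–Et3N (5:2), DMF, 40 °C
Reagents that add atoms: none
Why: Noyori–Ikariya asymmetric transfer hydrogenation run as a dynamic kinetic resolution: enol 6 tautomerises in the formic acid–triethylamine buffer to the racemic 2,3-dione 7, whose enantiomers interconvert through 6, and the ruthenium hydride with its N–H group transfers hydride and proton to the C3=O of one of them in the outer-sphere six-membered transition state. The closest known reaction type is the transfer-hydrogenative dynamic kinetic resolution of β-stereogenic α-keto esters and of α-substituted cyclic ketones. No ring is closed, since the oxolan-2-one ring is already present and only the C3–H and (by tautomerisation) C4–H bonds are formed. C4 is controlled by the catalyst through matched double selection: the ligand fixes the carbonyl face (with the ester-type C2 carbonyl in the place usually held by an aryl group the (S,S)-ligand should lead to 3S, and the (R,R)-ligand would be used if the sense proved opposite), while the ring directs hydride anti to the C4 benzyl group, so that only the 4S dione should react fast and the cis-(3S,4S) alcohol should result. The step needs discrimination between the enantiomers of 7 together with fast racemisation, and the substrate secures the latter because H–C4 is the enolisable α-hydrogen of a ketone flanked by the lactone carbonyl and the enol is the resting state. The C3 configuration formed here is not needed later, since step 7 erases it, so only the purity at C4 counts.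

**Step 4**
Reactants: 9 vanillin (4-hydroxy-3-methoxybenzaldehyde)
Product: 10 4-[(tert-butyldimethylsilyl)oxy]-3-methoxybenzaldehyde
Conditions: TBSCl (1.1 equiv), imidazole (2.2 equiv), CH2Cl2, rt
Reagents that add atoms: tert-butyldimethylsilyl chloride, CC(C)(C)[Si](C)(C)Cl
Why: Imidazole-mediated silylation of the phenol gives a protecting group that should tolerate the amide base of step 7 and is removed by fluoride.

**Step 5**
Reactants: 10 4-[(tert-butyldimethylsilyl)oxy]-3-methoxybenzaldehyde
Product: 11 {4-[(tert-butyldimethylsilyl)oxy]-3-methoxyphenyl}methanol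
Conditions: NaBH4 (0.5 equiv), THF–MeOH, 0 °C, short contact
Reagents that add atoms: none
Why: Borohydride 1,2-reduction of the aryl aldehyde is fast at 0 °C, and the short contact time should keep the aryl silyl ether intact.

**Step 6**
Reactants: 11 {4-[(tert-butyldimethylsilyl)oxy]-3-methoxyphenyl}methanol
Product: 12 [4-(bromomethyl)-2-methoxyphenoxy](tert-butyl)dimethylsilane
Conditions: CBr4 (1.2 equiv), PPh3 (1.2 equiv), CH2Cl2, 0 °C; short silica pad, used the same day
Reagents that add atoms: carbon tetrabromide, BrC(Br)(Br)Br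
Why: Appel bromination converts the benzylic alcohol under neutral conditions, so no acid is formed that could cleave the aryl silyl ether or ionise the electron-rich benzylic bromide.

**Step 7**
Reactants: 8 (3S,4S)-4-(3,4-dimethoxybenzyl)-3-hydroxyoxolan-2-one; 12 [4-(bromomethyl)-2-methoxyphenoxy](tert-butyl)dimethylsilane
Product: 14 (3S,4S)-3-{4-[(tert-butyldimethylsilyl)oxy]-3-methoxybenzyl}-4-(3,4-dimethoxybenzyl)-3-hydroxyoxolan-2-one, via dilithium enediolate 13 (not isolated)
Conditions: LiN(iPr)2 (2.2 equiv, commercial solution), THF, −78 → −30 °C; 12 (1.2 equiv), DMPU, −78 → −40 °C; aq NH4Cl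
Reagents that add atoms: none
Why: Alkylation of an α-hydroxy lactone dianion (the α-hydroxy counterpart of the Fráter–Seebach alkylation): double deprotonation flattens C3, and the benzylic bromide should attack C3 on the ring face opposite the C4 benzyl group (1,2-induction), which places the two benzyl groups trans and the hydroxyl cis to the C4 benzyl group, that is 3S.

**Step 8**
Reactants: 14 (3S,4S)-3-{4-[(tert-butyldimethylsilyl)oxy]-3-methoxybenzyl}-4-(3,4-dimethoxybenzyl)-3-hydroxyoxolan-2-one
Product: 15 trachelogenin, (3S,4S)-4-(3,4-dimethoxybenzyl)-3-hydroxy-3-(4-hydroxy-3-methoxybenzyl)oxolan-2-one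
Conditions: Bu4NF (1.1 equiv), AcOH (1.2 equiv), THF, 0 °C
Reagents that add atoms: none
Why: Fluoride-mediated desilylation cleaves the aryl O–Si bond, the acetic acid buffer should keep the phenoxide from opening the lactone, and neither stereocentre is acidic or ionisable under these conditions.

**Compound list**
1 | ethyl 3-(3,4-dimethoxyphenyl)propanoate | CCOC(=O)CCc1ccc(OC)c(OC)c1 | starting material
2 | diethyl oxalate | CCOC(=O)C(=O)OCC | starting material
3 | diethyl 2-(3,4-dimethoxybenzyl)-3-oxobutanedioate (racemic) | CCOC(=O)C(=O)C(Cc1ccc(OC)c(OC)c1)C(=O)OCC | intermediate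
4 | formaldehyde | C=O | starting material
5 | ethyl 3-(3,4-dimethoxybenzyl)-4,5-dioxooxolane-3-carboxylate (racemic) | CCOC(=O)C1(Cc2ccc(OC)c(OC)c2)COC(=O)C1=O | intermediate
6 | 4-(3,4-dimethoxybenzyl)-3-hydroxyfuran-2(5H)-one | OC1=C(Cc2ccc(OC)c(OC)c2)COC1=O | intermediate
7 | 4-(3,4-dimethoxybenzyl)oxolane-2,3-dione (racemic keto tautomer of 6) | O=C1C(=O)OCC1Cc1ccc(OC)c(OC)c1 | intermediate
8 | (3S,4S)-4-(3,4-dimethoxybenzyl)-3-hydroxyoxolan-2-one | O[C@@H]1C(=O)OC[C@@H]1Cc1ccc(OC)c(OC)c1 | intermediate
9 | vanillin | COc1cc(C=O)ccc1O | starting material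
10 | 4-[(tert-butyldimethylsilyl)oxy]-3-methoxybenzaldehyde | COc1cc(C=O)ccc1O[Si](C)(C)C(C)(C)C | intermediate
11 | {4-[(tert-butyldimethylsilyl)oxy]-3-methoxyphenyl}methanol | COc1cc(CO)ccc1O[Si](C)(C)C(C)(C)C | intermediate
12 | [4-(bromomethyl)-2-methoxyphenoxy](tert-butyl)dimethylsilane | COc1cc(CBr)ccc1O[Si](C)(C)C(C)(C)C | intermediate
13 | dilithium (4S)-4-(3,4-dimethoxybenzyl)-4,5-dihydrofuran-2,3-bis(olate) | [Li+].[Li+].[O-]C1=C([O-])OC[C@@H]1Cc1ccc(OC)c(OC)c1 | intermediate
14 | (3S,4S)-3-{4-[(tert-butyldimethylsilyl)oxy]-3-methoxybenzyl}-4-(3,4-dimethoxybenzyl)-3-hydroxyoxolan-2-one | COc1cc(C[C@@]2(O)C(=O)OC[C@@H]2Cc2ccc(OC)c(OC)c2)ccc1O[Si](C)(C)C(C)(C)C | intermediate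
15 | trachelogenin, (3S,4S)-4-(3,4-dimethoxybenzyl)-3-hydroxy-3-(4-hydroxy-3-methoxybenzyl)oxolan-2-one | COc1cc(C[C@@]2(O)C(=O)OC[C@@H]2Cc2ccc(OC)c(OC)c2)ccc1O | target

**Step count and risks**
Total step count: 8. Longest linear sequence: 5 steps (steps 1, 2, 3, 7, 8); steps 4–6 form the side branch to bromide 12.

The three steps most likely to fail:

1. Step 3. The catalyst may discriminate poorly between the two enantiomers of the keto tautomer, which would erode the enantiopurity at C4, or the enol resting state may release the ketone too slowly for useful turnover. Fallback (resolution instead of asymmetric reduction): from 6, heterogeneous hydrogenation (H2, 3 atm, Pd/C (palladium on carbon), EtOAc) adds both hydrogens to one face of the enol and should give racemic cis-hydroxy lactone rac-(3S,4S)-4-(3,4-dimethoxybenzyl)-3-hydroxyoxolan-2-one F1. Acetylation (Ac2O, pyridine) would give rac-(3S,4S)-4-(3,4-dimethoxybenzyl)-2-oxooxolan-3-yl acetate F2. Lipase-catalysed enantioselective hydrolysis (lipase from Burkholderia cepacia, phosphate buffer pH 7–MTBE, rt) should, by the empirical rule for secondary alcohols, cleave the 3S acetate, leaving (3R,4R)-4-(3,4-dimethoxybenzyl)-2-oxooxolan-3-yl acetate F3 to be removed by chromatography. A lipase of complementary preference would be screened if needed. The route is rejoined at 8.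

2. Step 7. The enediolate may be alkylated on oxygen, or the second deprotonation may remain incomplete so that starting material is recovered. Fallback (mono-enolate of a protected carbinol instead of the dianion): from 8, silylation (Et3SiCl, imidazole, DMF, rt) would give (3S,4S)-4-(3,4-dimethoxybenzyl)-3-[(triethylsilyl)oxy]oxolan-2-one F4. Its lithium enolate (LiN(iPr)2, 1.1 equiv, THF, −78 °C) would be alkylated with 12, again anti to the C4 benzyl group, to (3S,4S)-3-{4-[(tert-butyldimethylsilyl)oxy]-3-methoxybenzyl}-4-(3,4-dimethoxybenzyl)-3-[(triethylsilyl)oxy]oxolan-2-one F5. Bu4NF–AcOH (THF, 0 °C → rt) would then remove both silyl groups, and the route is rejoined at 15.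

3. Step 2. Under the basic hydroxymethylation conditions the keto lactone ester may fragment by attack at its C3 ketone, carbon–carbon cleavage and β-elimination of the ring oxygen (deoxalylation) before it can be decarboxylated. Fallback (decarboxylation before hydroxymethylation): from 3, hydrolysis and decarboxylation (2 M H2SO4, reflux) would give 4-(3,4-dimethoxyphenyl)-2-oxobutanoic acid F6. Its sodium salt would be hydroxymethylated with one equivalent of aqueous formaldehyde (NaHCO3, H2O, rt) to racemic 3-(3,4-dimethoxybenzyl)-4-hydroxy-2-oxobutanoic acid F7, which should lactonise and enolise on acidification and warming (2 M HCl, 60 °C). The route is rejoined at 6.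

**Further compounds**
F1 | step 3 | rac-(3S,4S)-4-(3,4-dimethoxybenzyl)-3-hydroxyoxolan-2-one (racemic cis, one enantiomer drawn) | O[C@@H]1C(=O)OC[C@@H]1Cc1ccc(OC)c(OC)c1
F2 | step 3 | rac-(3S,4S)-4-(3,4-dimethoxybenzyl)-2-oxooxolan-3-yl acetate (racemic cis, one enantiomer drawn) | CC(=O)O[C@@H]1C(=O)OC[C@@H]1Cc1ccc(OC)c(OC)c1
F3 | step 3 | (3R,4R)-4-(3,4-dimethoxybenzyl)-2-oxooxolan-3-yl acetate | CC(=O)O[C@H]1C(=O)OC[C@H]1Cc1ccc(OC)c(OC)c1
F4 | step 7 | (3S,4S)-4-(3,4-dimethoxybenzyl)-3-[(triethylsilyl)oxy]oxolan-2-one | CC[Si](CC)(CC)O[C@@H]1C(=O)OC[C@@H]1Cc1ccc(OC)c(OC)c1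
F5 | step 7 | (3S,4S)-3-{4-[(tert-butyldimethylsilyl)oxy]-3-methoxybenzyl}-4-(3,4-dimethoxybenzyl)-3-[(triethylsilyl)oxy]oxolan-2-one | COc1cc(C[C@@]2(O[Si](CC)(CC)CC)C(=O)OC[C@@H]2Cc2ccc(OC)c(OC)c2)ccc1O[Si](C)(C)C(C)(C)C
F6 | step 2 | 4-(3,4-dimethoxyphenyl)-2-oxobutanoic acid | O=C(O)C(=O)CCc1ccc(OC)c(OC)c1
F7 | step 2 | 3-(3,4-dimethoxybenzyl)-4-hydroxy-2-oxobutanoic acid (racemic) | OCC(Cc1ccc(OC)c(OC)c1)C(=O)C(=O)O
A1 | direct plan | (E)-2-[4-(benzyloxy)-3-methoxybenzyl]-4-[(tert-butyldimethylsilyl)oxy]but-2-en-1-ol | OC/C(Cc1ccc(OCc2ccccc2)c(OC)c1)=C/CO[Si](C)(C)C(C)(C)C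
A2 | direct plan | {(2R,3R)-2-[4-(benzyloxy)-3-methoxybenzyl]-3-{[(tert-butyldimethylsilyl)oxy]methyl}oxiran-2-yl}methanol | OC[C@@]1(Cc2ccc(OCc3ccccc3)c(OC)c2)O[C@@H]1CO[Si](C)(C)C(C)(C)C
A3 | direct plan | (3,4-dimethoxybenzyl)magnesium chloride | COc1ccc(C[Mg]Cl)cc1OC
A4 | direct plan | (2S,3S)-2-[4-(benzyloxy)-3-methoxybenzyl]-3-{[(tert-butyldimethylsilyl)oxy]methyl}-4-(3,4-dimethoxyphenyl)butane-1,2-diol | OC[C@](O)(Cc1ccc(OCc2ccccc2)c(OC)c1)[C@H](CO[Si](C)(C)C(C)(C)C)Cc1ccc(OC)c(OC)c1
A5 | direct plan | (2S,3S)-2-[4-(benzyloxy)-3-methoxybenzyl]-3-{[(tert-butyldimethylsilyl)oxy]methyl}-4-(3,4-dimethoxyphenyl)-2-hydroxybutanal | O=C[C@](O)(Cc1ccc(OCc2ccccc2)c(OC)c1)[C@H](CO[Si](C)(C)C(C)(C)C)Cc1ccc(OC)c(OC)c1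
A6 | direct plan | (3S,4S)-3-[4-(benzyloxy)-3-methoxybenzyl]-4-(3,4-dimethoxybenzyl)-3-hydroxyoxolan-2-one | COc1cc(C[C@@]2(O)C(=O)OC[C@@H]2Cc2ccc(OC)c(OC)c2)ccc1OCc1ccccc1
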